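## Structural features

The target is a germacranolide: a ten-membered carbocycle (C1–C10) fused through C6 and C7 to a five-membered unsaturated lactone (O6–C12(=O)–C11=C7), whose tetrasubstituted alkene carries the acetoxymethyl carbon C13. Two trans trisubstituted epoxides sit on the ring (C1/C10 with methyl C14, C4/C5 with methyl C15), and O8 carries the (2R)-3-chloro-2-hydroxy-2-methylpropanoyl group. The six ring stereocentres (1R,4R,5R,6S,8S,10R) fall into two runs, C4–C5–C6 and C8/C10–C1, separated by the sp2 carbon C7; O6 and O8 are syn across C7, and both methyl groups lie on the face opposite to these oxygens. Fragile groups are the 13-acetoxy-7(11)-en-12,6-olide (open to SN2′ loss of acetate and to γ-deprotonation at C6), the epoxides (transannular opening under acid) and the chlorohydrin (closure to a glycidate under base). The real difficulty is to close a ten-membered ring containing three planar units without loss of alkene geometry, before any fragile group exists. A second difficulty is that C12 and C13 are equivalent CH2O arms on C11 until O6 tells them apart. The key step uses the fact that C2–C3 is the one ring bond joining two CH2 groups, each of which stands next to one of the trisubstituted double bonds (C1=C10, C4=C5) from which the epoxides derive.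

## Logic of the disconnections

44 to 43. The four C–O bonds of the two oxiranes are cut first. They are the most acid-sensitive groups and each maps onto an E-trisubstituted alkene. Four stereocentres disappear. The forward step must epoxidise both ring alkenes on their outer faces and leave the electron-poor C7=C11 bond alone.

43 to 36 and 41. The O8–acyl bond is cut so that the base-labile chlorohydrin enters late. The side chain becomes a chiral-pool piece (41 from 39 from 37). The forward step must acylate a hindered secondary allylic alcohol without disturbing the allylic acetate, and the tertiary hydroxyl of the acid must be masked.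

36 to 29 (through 35, 33, 32, 31, 30). The O8–Si bond is restored, the lactone is taken back at C12 to the ene-1,4-diol level (33), the C13 acetate is removed (31) and the O6/O12 acetal is traced to the PMB ether (30) and the acetonide (29). This is done because C12 and C13 must be distinguished by a reaction that only the CH2OH cis to C6 can undergo. The gain is that 29 carries only ethers, acetals and a silyl ether. The forward demand is intramolecular capture of the oxidised PMB carbon by that one hydroxyl.

29 to 26 (through 28). The C2–H bond is replaced by C2–S and then the C2–C3 bond is cut. It is the only ring bond between two methylenes, both allylic, so a sulfonyl group at C2 turns one electrophilic allylic terminus into a nucleophile. The ring and one skeletal bond are removed and no stereocentre is affected. The forward demand is end-to-end SN2 alkylation at high dilution with α-attack of the allyl anion.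

26 to 21 and 22 (through 25, 24). The C3–Br and C2–S bonds are cut back to two primary allylic oxygens, told apart as free alcohol and primary silyl ether. The sulfone is introduced only after all organolithium chemistry, because its α-protons would not survive it. The forward demand is selective cleavage of a primary silyl ether beside a secondary one.

21 to 15 and 18 (through 20, 19; 18 from 16). The C8–C9 bond is cut by a vinylogous aldol transform. It delivers C9, C10, C14, C1 and C2 with the E alkene in one step from a senecioate dienolate. The forward demand is catalyst-controlled Si-face attack on a hindered enal that already carries C6.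

15 to 4 and 8 (through 13, 12, 11, 10). The formyl carbon C8 is removed from C7 (C–Br), the PMB ether and the C6–H bond are cut (ketone 11), and the C5–C6 bond is cut. C6 is thereby set by reagent control on a ketone flanked by two alkenyl groups of very different size. The forward demand is a selective carbonyl reduction and a low-temperature bromine–lithium exchange next to an allylic ether.

4 to 1 (through 2) and 8 to 5 (through 7). The C7–CHO bond and the C7=C11 bond are cut back to the symmetric ketone, and the alkenyl iodide is cut to an alkyne by carbometalation. Because C11 carries two identical arms, the tetrasubstituted alkene has no geometry to control. The forward demand is a stable 1-bromo-1-lithioalkene and syn carboalumination.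

## Other disconnections considered

Alternative 1: The cut is the O–C5 bond of the 4,5-epoxide together with the O6–C12 acyl bond, leading back from the bis-silyl diepoxy butenolide A1 to the tertiary alcohol A2, which carries a cis-5,6-epoxide and a C12 methyl ester. In the forward step NaH forms the C4 alkoxide, which opens the oxirane at C5 with inversion (Payne rearrangement), and the freed C6 alkoxide closes the lactone.
- In its favour: the 4,5-epoxide is set by a stereospecific displacement, not by facial selectivity, and lactonisation makes the rearrangement irreversible. C12 (ester) and C13 (silyl ether) are already different in A2; on that point it is better than the chosen plan, which spends four steps on the distinction.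
- Against it: A2 presupposes a Z-configured C5=C6 bond inside the ten-membered ring, a defined geometry at the tetrasubstituted C7=C11 bond (no symmetry helps), a configured tertiary carbinol and a face-selective cis-epoxidation. The C4 alkoxide may also attack the 1,10-epoxide across the ring. After A1 two silyl groups must still be exchanged for acetate and the chlorohydrin ester on a diepoxide.
- Comparison: the elementary step is as reliable mechanistically as the chosen SN2 alkylation. The ring-forming problem is not addressed at all, and the number of steps to A2 would probably exceed that to 26.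

Alternative 2: The cut is C3–C4 together with O–C5, leading from the open-chain epoxide A3 to the α-chloro methyl ketone A4 and the homoallylic Grignard reagent A5. In the forward step A5, with CeCl3, adds to the ketone anti to chlorine (Cornforth model) and the alkoxide displaces chloride.
- In its favour: it is convergent, the trans-epoxide is set by acyclic control independent of any ring conformation, and CeCl3 suppresses enolisation.
- Against it: the chloride-bearing centre of A4 is α to a ketone and can epimerise, and the neighbouring silyloxy group may compete with the Cornforth arrangement. The epoxide must then survive everything that follows, including a ring closure at C8–C9 that would have to create the C8 carbinol at the same time.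
- Comparison: it is better than the chosen plan in that the C4/C5 configuration does not depend on a macrocycle. The advantage is small, since the 4,5-alkene is the better-controlled of the two epoxidations in the chosen plan (A(1,3) strain). It leaves the macrocyclisation unsolved and is not shorter.

Alternative 3: The cut is C7–C8, leading from the dienolide A6 (the same compound as 36 of the chosen route) to the β-iodobutenolide aldehyde A7. In the forward step NiCl2/CrCl2 converts the vinyl iodide into a vinylchromium species that adds to the aldehyde, closing the ring and creating C8 (Nozaki–Hiyama–Kishi reaction).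
- In its favour: the butenolide with its C13 acetate is built on a small fragment, so no late C12/C13 differentiation is needed. The conditions tolerate lactone and acetate. Only acylation and epoxidation remain after ring closure; in step economy after cyclisation it is clearly better.
- Against it: the ring closure must also set C8, controlled only by C6 across the planar C7. The γ-hydrogen at C6 of A7 is acidic and doubly allylic, and the aldehyde is β,γ-unsaturated. The nucleophilic carbon is a fully substituted, electron-poor alkenyl carbon, and stoichiometric divalent chromium is needed at high dilution.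
- Comparison: ring size and preformed E,E-diene are equal in both plans. The chosen plan closes between two sp3 carbons and creates no lasting stereocentre, so its outcome does not rest on macrocyclic diastereoselection.

Key step: step 17

Remark: positions are given in germacrane numbering (C1–C15) for open-chain compounds as well; 28 (C2 epimers) and 31/32 (acetal epimers) are carried as mixtures because those centres are removed later; 37 is treated as a commercial chiral-pool acid. The configurations of 26 and 28 were checked against 44 and agree with it: C6 is R up to 43 and S in 44 only because the epoxide raises the priority of C5.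

## Route

Step 1
Reactants: 1 2,2-dimethyl-1,3-dioxan-5-one
Product: 2 5-(dibromomethylidene)-2,2-dimethyl-1,3-dioxane
Conditions: CBr4, PPh3, CH2Cl2, 0 °C → rt
Reagents that add atoms: carbon tetrabromide, BrC(Br)(Br)Br
Why: Ramirez dibromo-olefination (first stage of the Corey–Fuchs sequence) of a ketone activated by two α-oxygens; C11 carries two identical arms, so the tetrasubstituted alkene has no geometry to control.

Step 2
Reactants: 2 5-(dibromomethylidene)-2,2-dimethyl-1,3-dioxane
Product: 4 bromo enal 2-bromo-2-(2,2-dimethyl-1,3-dioxan-5-ylidene)acetaldehyde, via 1-bromo-1-lithioalkene 3 (not isolated)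
Conditions: n-BuLi (1.05 equiv), THF/Et2O, −100 °C; DMF, −100 → −78 °C; aq. NH4Cl
Reagents that add atoms: N,N-dimethylformamide, CN(C)C=O
Why: Bromine–lithium exchange gives the carbenoid, kept below −90 °C where Fritsch–Buttenberg–Wiechell shift and α-elimination are slow, and DMF formylates it; the two bromines of 2 are equivalent, so there is no selectivity issue.

Step 3
Reactants: 5 propargyl alcohol
Product: 7 (E)-3-iodo-2-methylprop-2-en-1-ol, via alkenylalane 6 (not isolated)
Conditions: Me3Al (3 equiv), Cp2ZrCl2 (0.25 equiv), CH2Cl2, 0 °C → rt; I2, THF, −30 °C; aq. potassium sodium tartrate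
Reagents that add atoms: trimethylaluminium, C[Al](C)C; iodine, II
Why: Negishi carboalumination adds Me–Al syn with methyl on the internal carbon, and iodinolysis of the C–Al bond proceeds with retention; this fixes the E geometry of the future C4=C5 alkene.

Step 4
Reactants: 7 (E)-3-iodo-2-methylprop-2-en-1-ol
Product: 8 (E)-tert-butyl[(3-iodo-2-methylprop-2-en-1-yl)oxy]dimethylsilane
Conditions: TBSCl, imidazole, CH2Cl2, 0 °C → rt
Reagents that add atoms: tert-butyldimethylsilyl chloride, CC(C)(C)[Si](C)(C)Cl
Why: Standard silylation of a primary alcohol; a primary silyl ether is chosen because it can later be removed beside a secondary one.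

Step 5
Reactants: 8 (E)-tert-butyl[(3-iodo-2-methylprop-2-en-1-yl)oxy]dimethylsilane; 4 bromo enal
Product: 10 racemic bromo dienol (3E)-1-bromo-5-[(tert-butyldimethylsilyl)oxy]-1-(2,2-dimethyl-1,3-dioxan-5-ylidene)-4-methylpent-3-en-2-ol, via alkenyllithium 9 (not isolated)
Conditions: 8, t-BuLi (2.05 equiv), Et2O, −78 °C; then 4, −78 °C; aq. NH4Cl
Reagents that add atoms: none
Why: Iodine–lithium exchange retains alkene geometry and the alkenyllithium adds 1,2 to the aldehyde faster than it attacks the vinyl bromide; the carbinol is made racemic on purpose because the centre is erased in step 6.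

Step 6
Reactants: 10 racemic bromo dienol
Product: 11 bromo dienone (3E)-1-bromo-5-[(tert-butyldimethylsilyl)oxy]-1-(2,2-dimethyl-1,3-dioxan-5-ylidene)-4-methylpent-3-en-2-one
Conditions: MnO2, CH2Cl2, rt
Reagents that add atoms: none
Why: MnO2 oxidation of a doubly allylic alcohol to the cross-conjugated ketone; silyl ether, acetonide and vinyl bromide are inert.

Step 7
Reactants: 11 bromo dienone
Product: 12 (2R,3E)-1-bromo-5-[(tert-butyldimethylsilyl)oxy]-1-(2,2-dimethyl-1,3-dioxan-5-ylidene)-4-methylpent-3-en-2-ol
Conditions: Me-CBS oxazaborolidine (0.3 equiv, enantiomer giving the 2R alcohol), catecholborane (1.5 equiv), toluene/CH2Cl2, −78 °C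
Reagents that add atoms: none
Why: Corey–Bakshi–Shibata reduction; the fully substituted α-bromoalkenyl group acts as the large substituent and CH=C(Me) as the small one, so the catalyst of the required handedness should give the R carbinol, which has the spatial arrangement of C6 in 44. α-Bromo enones are a well-behaved substrate class for this reduction.

Step 8
Reactants: 12 (2R)-bromo dienol
Product: 13 PMB ether 5-[(2R,3E)-1-bromo-5-[(tert-butyldimethylsilyl)oxy]-2-[(4-methoxybenzyl)oxy]-4-methylpent-3-en-1-ylidene]-2,2-dimethyl-1,3-dioxane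
Conditions: NaH, PMBCl, Bu4NI (cat.), DMF, 0 °C → rt
Reagents that add atoms: 4-methoxybenzyl chloride, COc1ccc(CCl)cc1
Why: Williamson etherification; the alkoxide has no elimination pathway, and the PMB group is chosen because it later serves to tell C12 from C13.

Step 9
Reactants: 13 PMB ether
Product: 15 enal (3R,4E)-6-[(tert-butyldimethylsilyl)oxy]-2-(2,2-dimethyl-1,3-dioxan-5-ylidene)-3-[(4-methoxybenzyl)oxy]-5-methylhex-4-enal, via alkenyllithium 14 (not isolated)
Conditions: t-BuLi (2.1 equiv), Et2O, −78 °C; DMF, −78 → −40 °C; aq. NH4Cl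
Reagents that add atoms: N,N-dimethylformamide, CN(C)C=O
Why: Bromine–lithium exchange on the vinyl bromide followed by formylation; the β-alkoxy vinyllithium is kept at −78 °C, where 2-lithioallyl ethers persist, to avoid elimination to an allene.

Step 10
Reactants: 16 methyl 3-methylbut-2-enoate
Product: 18 silyl dienol ether tert-butyl[(1-methoxy-3-methylbuta-1,3-dien-1-yl)oxy]dimethylsilane, via lithium dienolate 17 (not isolated)
Conditions: LiN(i-Pr)2, THF, −78 °C; TBSCl, DMPU, −78 °C → rt
Reagents that add atoms: tert-butyldimethylsilyl chloride, CC(C)(C)[Si](C)(C)Cl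
Why: Kinetic γ-deprotonation gives the cross-conjugated dienolate, which is silylated on oxygen; the ketene acetal geometry is irrelevant because no α-stereocentre is formed later.

Step 11
Reactants: 15 enal; 18 silyl dienol ether
Product: 19 methyl (2E,5S,7R,8E)-10-[(tert-butyldimethylsilyl)oxy]-6-(2,2-dimethyl-1,3-dioxan-5-ylidene)-5-hydroxy-7-[(4-methoxybenzyl)oxy]-3,9-dimethyldeca-2,8-dienoate
Conditions: SiCl4 (1.1 equiv), 2,2′-binaphthyldiamine-derived bisphosphoramide (Si-face-selective antipode, 5 mol%), i-Pr2NEt, CH2Cl2, −78 °C; aq. NaHCO3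
Reagents that add atoms: none
Why: Catalytic enantioselective vinylogous Mukaiyama aldol addition with Lewis-base-activated SiCl4: the dienolate reacts at its γ-carbon and gives the E-enoate, and the catalyst antipode is chosen so that bond formation on the Si face of the aldehyde sets 8S, with catalyst control expected to override the resident C6 centre. Bulk SiCl4 is a weak Lewis acid and should leave acetonide, PMB and silyl ethers intact.

Step 12
Reactants: 19 hydroxy enoate
Product: 20 methyl (2E,5S,7R,8E)-5,10-bis[(tert-butyldimethylsilyl)oxy]-6-(2,2-dimethyl-1,3-dioxan-5-ylidene)-7-[(4-methoxybenzyl)oxy]-3,9-dimethyldeca-2,8-dienoate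
Conditions: TBSOTf, 2,6-lutidine, CH2Cl2, −78 → 0 °C
Reagents that add atoms: tert-butyldimethylsilyl triflate, CC(C)(C)[Si](C)(C)OS(=O)(=O)C(F)(F)F
Why: Silyl triflate/lutidine silylation of a hindered secondary alcohol; the conditions are non-acidic, so acetonide and PMB ether persist.

Step 13
Reactants: 20 bis-silyl enoate
Product: 21 allylic alcohol (2E,5S,7R,8E)-5,10-bis[(tert-butyldimethylsilyl)oxy]-6-(2,2-dimethyl-1,3-dioxan-5-ylidene)-7-[(4-methoxybenzyl)oxy]-3,9-dimethyldeca-2,8-dien-1-ol
Conditions: i-Bu2AlH (2.5 equiv), CH2Cl2, −78 °C; aq. potassium sodium tartrate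
Reagents that add atoms: none
Why: 1,2-Reduction of the enoate to the E-allylic alcohol; no other reducible group is present.

Step 14
Reactants: 21 allylic alcohol; 22 sodium benzenesulfinate
Product: 24 allylic sulfone [(2E,5S,7R,8E)-5,10-bis[(tert-butyldimethylsilyl)oxy]-6-(2,2-dimethyl-1,3-dioxan-5-ylidene)-7-[(4-methoxybenzyl)oxy]-3,9-dimethyldeca-2,8-dien-1-yl] phenyl sulfone, via allylic mesylate 23 (not isolated)
Conditions: MsCl, Et3N, CH2Cl2, −20 °C; then PhSO2Na, DMF, rt
Reagents that add atoms: none
Why: Mesylation and in-flask SN2 displacement by the sulfur terminus of the sulfinate at the primary allylic carbon; the sulfone is installed only now because its α-protons would not survive the organolithium steps.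

Step 15
Reactants: 24 allylic sulfone
Product: 25 sulfonyl alcohol (2E,4R,6S,8E)-6-[(tert-butyldimethylsilyl)oxy]-5-(2,2-dimethyl-1,3-dioxan-5-ylidene)-4-[(4-methoxybenzyl)oxy]-2,8-dimethyl-10-(phenylsulfonyl)deca-2,8-dien-1-ol
Conditions: HF·pyridine, pyridine, THF, 0 °C
Reagents that add atoms: none
Why: Buffered HF·pyridine cleaves the unhindered primary allylic silyl ether much faster than the hindered secondary one at O8 and does not touch the acetonide.

Step 16
Reactants: 25 sulfonyl alcohol
Product: 26 sulfone bromide [(2E,5S,7R,8E)-10-bromo-5-[(tert-butyldimethylsilyl)oxy]-6-(2,2-dimethyl-1,3-dioxan-5-ylidene)-7-[(4-methoxybenzyl)oxy]-3,9-dimethyldeca-2,8-dien-1-yl] phenyl sulfone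
Conditions: CBr4, PPh3, 2,6-lutidine, CH2Cl2, −20 °C
Reagents that add atoms: carbon tetrabromide, BrC(Br)(Br)Br
Why: Appel bromination of the primary allylic alcohol, an SN2 process at the unhindered carbon under buffered conditions; sulfone, PMB ether and acetal are inert.

Step 17
Reactants: 26 sulfone bromide
Product: 28 ten-membered sulfone (1(10)E,4E,6R,8S)-8-[(tert-butyldimethylsilyl)oxy]-12,13-(isopropylidenedioxy)-6-[(4-methoxybenzyl)oxy]-2-(phenylsulfonyl)germacra-1(10),4,7(11)-triene (C2 epimers), via sodium sulfonyl carbanion 27 (not isolated)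
Conditions: NaN(SiMe3)2 (1.5 equiv), THF, 0 °C, 26 added over 8 h by syringe pump (final ca. 2 mM)
Reagents that add atoms: none
Why: NaN(SiMe3)2 removes a proton from C2, the only carbon acid within reach of the base (flanked by the sulfonyl group and the C1=C10 alkene), to give the allyl anion 27. The anion displaces the primary allylic bromide at C3 by direct SN2 attack and forms C2–C3. The closest known reaction type is the intramolecular alkylation of an allylic sulfone or sulfide carbanion by an allylic halide, used to close (E,E)-cyclodeca-1,5-dienes and larger 1,5-diene macrocycles before reductive removal of sulfur. The ring closes in a 10-exo-tet mode, end to end, and slow addition at high dilution lets the first-order cyclisation outrun second-order dimerisation. No lasting stereocentre is created: C2 is stereogenic only through the sulfonyl group removed in step 18, so either epimer serves, while C6 and C8 carry no acidic hydrogen and both alkenes keep their E geometry because no metal–allyl intermediate is involved. The step needs α- and not γ-attack of the ambident anion and SN2 and not SN2′ displacement; the sulfonyl group localises charge at C2, and the bromide sits on an unhindered primary carbon whereas attack at C5 would close a strained eight-membered ring next to C6. The three planar units (two E-alkenes and C7) remove transannular hydrogens and hold the termini within reach.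

Step 18
Reactants: 28 ten-membered sulfone
Product: 29 (1(10)E,4E,6R,8S)-8-[(tert-butyldimethylsilyl)oxy]-12,13-(isopropylidenedioxy)-6-[(4-methoxybenzyl)oxy]germacra-1(10),4,7(11)-triene
Conditions: PdCl2(dppp) (10 mol%), LiBHEt3 (3 equiv), THF, 0 °C
Reagents that add atoms: none
Why: Palladium-catalysed hydride desulfonylation of an allylic sulfone: zerovalent palladium formed in the flask ionises the C2–S bond and hydride is delivered to the less substituted allyl terminus C2, which should keep the C1=C10 alkene trisubstituted and E. Ethers, acetal and silyl ether are inert to LiBHEt3, which is why the step comes before any ester exists.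

Step 19
Reactants: 29 acetonide
Product: 30 diol (1(10)E,4E,6R,8S)-8-[(tert-butyldimethylsilyl)oxy]-6-[(4-methoxybenzyl)oxy]germacra-1(10),4,7(11)-triene-12,13-diol
Conditions: PPTS (0.2 equiv), MeOH, rt
Reagents that add atoms: none
Why: Acid-catalysed transacetalisation to methanol; PPTS is mild enough for the secondary silyl ether, the PMB ether and the 1,5-diene.

Step 20
Reactants: 30 diol
Product: 31 6,12-O-(4-methoxybenzylidene) acetal of (6R,8S)-8-[(tert-butyldimethylsilyl)oxy]germacra-1(10),4,7(11)-triene-6,12,13-triol (acetal epimers; 13-OH free)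
Conditions: DDQ (1.2 equiv), 4 Å molecular sieves, CH2Cl2, 0 °C
Reagents that add atoms: none
Why: Oxidative acetalisation of a PMB ether: DDQ abstracts hydride from the benzylic CH2 and, without water, the oxocarbenium ion is captured by the only hydroxyl within reach, the CH2OH cis to C6. This closes a 4,7-dihydro-1,3-dioxepine of the kind cis-2-ene-1,4-diols form readily with aryl aldehydes, and thereby defines C12 (in the acetal) and C13 (free).

Step 21
Reactants: 31 benzylidene acetal
Product: 32 13-acetate of 31 (acetal epimers)
Conditions: Ac2O, pyridine, DMAP (cat.), CH2Cl2, 0 °C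
Reagents that add atoms: acetic anhydride, CC(=O)OC(C)=O
Why: Acetylation of the one free primary allylic alcohol places the C13 acetate of 44.

Step 22
Reactants: 32 acetal acetate
Product: 33 (6R,8S)-13-acetoxy-8-[(tert-butyldimethylsilyl)oxy]germacra-1(10),4,7(11)-triene-6,12-diol (C12 cis to C6)
Conditions: AcOH/THF/H2O (3:1:1), rt
Reagents that add atoms: none
Why: Mild acid hydrolysis of the aryl acetal through its stabilised dioxocarbenium ion; acetate and secondary silyl ether survive aqueous acetic acid at room temperature.

Step 23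
Reactants: 33 ene-1,4-diol
Product: 35 (6R,8S)-13-acetoxy-8-[(tert-butyldimethylsilyl)oxy]germacra-1(10),4,7(11)-trien-12,6-olide, via lactol 34 (not isolated)
Conditions: TEMPO (0.2 equiv), PhI(OAc)2 (2.5 equiv), CH2Cl2, rt
Reagents that add atoms: none
Why: TEMPO/PhI(OAc)2 oxidises the primary allylic alcohol in preference to the secondary one; the hydroxy aldehyde closes to the five-membered lactol with the cis C6 hydroxyl and is oxidised on to the butenolide without touching C6.

Step 24
Reactants: 35 silyl butenolide
Product: 36 (6R,8S)-13-acetoxy-8-hydroxygermacra-1(10),4,7(11)-trien-12,6-olide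
Conditions: HF·pyridine, THF, 0 °C → rt
Reagents that add atoms: none
Why: Acidic fluoride cleaves the secondary silyl ether under non-basic conditions, chosen because the 13-acetoxy butenolide would not tolerate basic fluoride.

Step 25
Reactants: 37 (R)-3-bromo-2-hydroxy-2-methylpropanoic acid
Product: 39 (R)-3-chloro-2-hydroxy-2-methylpropanoic acid, via sodium (S)-2-methylglycidate 38 (not isolated)
Conditions: NaOH (2.1 equiv), H2O, 0 °C → rt; then conc. HCl, 0 °C → rt
Reagents that add atoms: hydrogen chloride, Cl
Why: Hydroxide closes the bromohydrin to the glycidate by intramolecular SN2 at CH2Br, and HCl reopens it at the same primary carbon because the tertiary carbon is deactivated by the carboxyl group; the stereocentre is never touched, so the configuration of the pool acid is retained.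

Step 26
Reactants: 39 (R)-3-chloro-2-hydroxy-2-methylpropanoic acid
Product: 41 (S)-3-chloro-2-methyl-2-[(trimethylsilyl)oxy]propanoyl chloride, via bis(trimethylsilyl) derivative 40 (not isolated)
Conditions: Me3SiCl (2.2 equiv), pyridine, CH2Cl2, rt; then (COCl)2, DMF (cat.), 0 °C → rt; evaporation
Reagents that add atoms: chlorotrimethylsilane, C[Si](C)(C)Cl; oxalyl chloride, O=C(Cl)C(Cl)=O
Why: Both hydroxyl functions are silylated and the silyl ester is converted into the acid chloride by oxalyl chloride/DMF under neutral conditions; the tertiary silyl ether survives and blocks self-acylation and oxirane closure (the descriptor changes to S by priority only).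

Step 27
Reactants: 36 hydroxy butenolide; 41 silyloxy acid chloride
Product: 43 (6R,8S)-13-acetoxy-8-[(2R)-3-chloro-2-hydroxy-2-methylpropanoyloxy]germacra-1(10),4,7(11)-trien-12,6-olide, via trimethylsilyl ether 42 (not isolated)
Conditions: pyridine, DMAP (0.2 equiv), CH2Cl2, 0 °C → rt; then citric acid, MeOH, 0 °C
Reagents that add atoms: none
Why: DMAP-catalysed acylation of the hindered secondary allylic alcohol by the acid chloride, then mild acid methanolysis of the tertiary trimethylsilyl ether; weakly basic pyridine should not provoke SN2′ loss of the allylic acetate or epimerisation at C6.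

Step 28
Reactants: 43 triene ester
Product: 44 CNP0255009.1, (1R,4R,5R,6S,8S,10R)-13-acetoxy-8-[(2R)-3-chloro-2-hydroxy-2-methylpropanoyloxy]-1,10:4,5-diepoxygermacr-7(11)-en-12,6-olide
Conditions: mCPBA (2.3 equiv), NaHCO3, CH2Cl2, 0 °C
Reagents that add atoms: 3-chloroperoxybenzoic acid, OOC(=O)c1cccc(Cl)c1
Why: Prilezhaev epoxidation of the two electron-rich E-trisubstituted alkenes, stereospecifically trans at each; the butenolide alkene is too electron-poor to react. At C4=C5 minimised A(1,3) strain puts H6 in the alkene plane, so the peracid attacks the face on the side of O6 and away from C7 (4R,5R); at C1=C10 attack on the outer face of the crossed conformer with both methyl groups syn gives 1R,10R.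

## Compound list

1 | 2,2-dimethyl-1,3-dioxan-5-one | CC1(C)OCC(=O)CO1 | starting material
2 | 5-(dibromomethylidene)-2,2-dimethyl-1,3-dioxane | CC1(C)OCC(=C(Br)Br)CO1 | intermediate
3 | 5-[bromo(lithio)methylidene]-2,2-dimethyl-1,3-dioxane (not isolated) | [Li]C(Br)=C1COC(C)(C)OC1 | intermediate
4 | 2-bromo-2-(2,2-dimethyl-1,3-dioxan-5-ylidene)acetaldehyde | O=CC(Br)=C1COC(C)(C)OC1 | intermediate
5 | propargyl alcohol | C#CCO | starting material
6 | (E)-alkenylalane, dimethylaluminium alkoxide of 3-(dimethylalumino)-2-methylprop-2-en-1-ol (not isolated) | C[Al](C)OC/C(C)=C/[Al](C)C | intermediate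
7 | (E)-3-iodo-2-methylprop-2-en-1-ol | OC/C(C)=C/I | intermediate
8 | (E)-tert-butyl[(3-iodo-2-methylprop-2-en-1-yl)oxy]dimethylsilane | CC(C)(C)[Si](C)(C)OC/C(C)=C/I | intermediate
9 | (E)-3-[(tert-butyldimethylsilyl)oxy]-2-methylprop-1-en-1-yllithium (not isolated) | CC(C)(C)[Si](C)(C)OC/C(C)=C/[Li] | intermediate
10 | rac-(3E)-1-bromo-5-[(tert-butyldimethylsilyl)oxy]-1-(2,2-dimethyl-1,3-dioxan-5-ylidene)-4-methylpent-3-en-2-ol | CC(C)(C)[Si](C)(C)OC/C(C)=C/C(O)C(Br)=C1COC(C)(C)OC1 | intermediate
11 | (3E)-1-bromo-5-[(tert-butyldimethylsilyl)oxy]-1-(2,2-dimethyl-1,3-dioxan-5-ylidene)-4-methylpent-3-en-2-one | CC(C)(C)[Si](C)(C)OC/C(C)=C/C(=O)C(Br)=C1COC(C)(C)OC1 | intermediate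
12 | (2R,3E)-1-bromo-5-[(tert-butyldimethylsilyl)oxy]-1-(2,2-dimethyl-1,3-dioxan-5-ylidene)-4-methylpent-3-en-2-ol | CC(C)(C)[Si](C)(C)OC/C(C)=C/[C@@H](O)C(Br)=C1COC(C)(C)OC1 | intermediate
13 | 5-[(2R,3E)-1-bromo-5-[(tert-butyldimethylsilyl)oxy]-2-[(4-methoxybenzyl)oxy]-4-methylpent-3-en-1-ylidene]-2,2-dimethyl-1,3-dioxane | CC(C)(C)[Si](C)(C)OC/C(C)=C/[C@@H](OCc1ccc(OC)cc1)C(Br)=C1COC(C)(C)OC1 | intermediate
14 | alkenyllithium from 13, lithium in place of bromine at C7 (not isolated) | CC(C)(C)[Si](C)(C)OC/C(C)=C/[C@@H](OCc1ccc(OC)cc1)C([Li])=C1COC(C)(C)OC1 | intermediate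
15 | (3R,4E)-6-[(tert-butyldimethylsilyl)oxy]-2-(2,2-dimethyl-1,3-dioxan-5-ylidene)-3-[(4-methoxybenzyl)oxy]-5-methylhex-4-enal | CC(C)(C)[Si](C)(C)OC/C(C)=C/[C@@H](OCc1ccc(OC)cc1)C(C=O)=C1COC(C)(C)OC1 | intermediate
16 | methyl 3-methylbut-2-enoate | COC(=O)C=C(C)C | starting material
17 | lithium dienolate of 16 (not isolated) | [Li]OC(OC)=CC(C)=C | intermediate
18 | tert-butyl[(1-methoxy-3-methylbuta-1,3-dien-1-yl)oxy]dimethylsilane (ketene acetal geometry undefined, not carried on) | COC(O[Si](C)(C)C(C)(C)C)=CC(C)=C | intermediate
19 | methyl (2E,5S,7R,8E)-10-[(tert-butyldimethylsilyl)oxy]-6-(2,2-dimethyl-1,3-dioxan-5-ylidene)-5-hydroxy-7-[(4-methoxybenzyl)oxy]-3,9-dimethyldeca-2,8-dienoate | COC(=O)/C=C(C)/C[C@H](O)C(=C1COC(C)(C)OC1)[C@H](OCc1ccc(OC)cc1)/C=C(C)/CO[Si](C)(C)C(C)(C)C | intermediate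
20 | methyl (2E,5S,7R,8E)-5,10-bis[(tert-butyldimethylsilyl)oxy]-6-(2,2-dimethyl-1,3-dioxan-5-ylidene)-7-[(4-methoxybenzyl)oxy]-3,9-dimethyldeca-2,8-dienoate | COC(=O)/C=C(C)/C[C@H](O[Si](C)(C)C(C)(C)C)C(=C1COC(C)(C)OC1)[C@H](OCc1ccc(OC)cc1)/C=C(C)/CO[Si](C)(C)C(C)(C)C | intermediate
21 | (2E,5S,7R,8E)-5,10-bis[(tert-butyldimethylsilyl)oxy]-6-(2,2-dimethyl-1,3-dioxan-5-ylidene)-7-[(4-methoxybenzyl)oxy]-3,9-dimethyldeca-2,8-dien-1-ol | OC/C=C(C)/C[C@H](O[Si](C)(C)C(C)(C)C)C(=C1COC(C)(C)OC1)[C@H](OCc1ccc(OC)cc1)/C=C(C)/CO[Si](C)(C)C(C)(C)C | intermediate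
22 | sodium benzenesulfinate | [Na+].[O-]S(=O)c1ccccc1 | starting material
23 | methanesulfonate of 21 (not isolated) | CS(=O)(=O)OC/C=C(C)/C[C@H](O[Si](C)(C)C(C)(C)C)C(=C1COC(C)(C)OC1)[C@H](OCc1ccc(OC)cc1)/C=C(C)/CO[Si](C)(C)C(C)(C)C | intermediate
24 | [(2E,5S,7R,8E)-5,10-bis[(tert-butyldimethylsilyl)oxy]-6-(2,2-dimethyl-1,3-dioxan-5-ylidene)-7-[(4-methoxybenzyl)oxy]-3,9-dimethyldeca-2,8-dien-1-yl] phenyl sulfone | O=S(=O)(c1ccccc1)C/C=C(C)/C[C@H](O[Si](C)(C)C(C)(C)C)C(=C1COC(C)(C)OC1)[C@H](OCc1ccc(OC)cc1)/C=C(C)/CO[Si](C)(C)C(C)(C)C | intermediate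
25 | (2E,4R,6S,8E)-6-[(tert-butyldimethylsilyl)oxy]-5-(2,2-dimethyl-1,3-dioxan-5-ylidene)-4-[(4-methoxybenzyl)oxy]-2,8-dimethyl-10-(phenylsulfonyl)deca-2,8-dien-1-ol | O=S(=O)(c1ccccc1)C/C=C(C)/C[C@H](O[Si](C)(C)C(C)(C)C)C(=C1COC(C)(C)OC1)[C@H](OCc1ccc(OC)cc1)/C=C(C)/CO | intermediate
26 | [(2E,5S,7R,8E)-10-bromo-5-[(tert-butyldimethylsilyl)oxy]-6-(2,2-dimethyl-1,3-dioxan-5-ylidene)-7-[(4-methoxybenzyl)oxy]-3,9-dimethyldeca-2,8-dien-1-yl] phenyl sulfone | O=S(=O)(c1ccccc1)C/C=C(C)/C[C@H](O[Si](C)(C)C(C)(C)C)C(=C1COC(C)(C)OC1)[C@H](OCc1ccc(OC)cc1)/C=C(C)/CBr | intermediate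
27 | sodium salt of the C2 carbanion of 26 (not isolated) | [Na+].O=S(=O)(c1ccccc1)[CH-]/C=C(C)/C[C@H](O[Si](C)(C)C(C)(C)C)C(=C1COC(C)(C)OC1)[C@H](OCc1ccc(OC)cc1)/C=C(C)/CBr | intermediate
28 | (1(10)E,4E,6R,8S)-8-[(tert-butyldimethylsilyl)oxy]-12,13-(isopropylidenedioxy)-6-[(4-methoxybenzyl)oxy]-2-(phenylsulfonyl)germacra-1(10),4,7(11)-triene, C2 epimers | CC1(C)OCC(CO1)=C2[C@@H](O[Si](C)(C)C(C)(C)C)C/C(C)=C/C(S(=O)(=O)c1ccccc1)C/C(C)=C/[C@H]2OCc1ccc(OC)cc1 | intermediate
29 | (1(10)E,4E,6R,8S)-8-[(tert-butyldimethylsilyl)oxy]-12,13-(isopropylidenedioxy)-6-[(4-methoxybenzyl)oxy]germacra-1(10),4,7(11)-triene | CC1(C)OCC(CO1)=C2[C@@H](O[Si](C)(C)C(C)(C)C)C/C(C)=C/CC/C(C)=C/[C@H]2OCc1ccc(OC)cc1 | intermediate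
30 | (1(10)E,4E,6R,8S)-8-[(tert-butyldimethylsilyl)oxy]-6-[(4-methoxybenzyl)oxy]germacra-1(10),4,7(11)-triene-12,13-diol | OCC(CO)=C1[C@@H](O[Si](C)(C)C(C)(C)C)C/C(C)=C/CC/C(C)=C/[C@H]1OCc1ccc(OC)cc1 | intermediate
31 | 6,12-O-(4-methoxybenzylidene) acetal of (6R,8S)-8-[(tert-butyldimethylsilyl)oxy]germacra-1(10),4,7(11)-triene-6,12,13-triol, acetal epimers | OC/C3=C1\[C@@H](O[Si](C)(C)C(C)(C)C)C/C(C)=C/CC/C(C)=C/[C@H]1OC(c1ccc(OC)cc1)OC3 | intermediate
32 | 13-acetate of 31, acetal epimers | CC(=O)OC/C3=C1\[C@@H](O[Si](C)(C)C(C)(C)C)C/C(C)=C/CC/C(C)=C/[C@H]1OC(c1ccc(OC)cc1)OC3 | intermediate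
33 | (6R,8S)-13-acetoxy-8-[(tert-butyldimethylsilyl)oxy]germacra-1(10),4,7(11)-triene-6,12-diol, C12 cis to C6 | CC(=O)OC/C(CO)=C1\[C@@H](O[Si](C)(C)C(C)(C)C)C/C(C)=C/CC/C(C)=C/[C@H]1O | intermediate
34 | lactol of 35, C12 epimers (not isolated) | CC(=O)OCC1=C2[C@@H](O[Si](C)(C)C(C)(C)C)C/C(C)=C/CC/C(C)=C/[C@H]2OC1O | intermediate
35 | (6R,8S)-13-acetoxy-8-[(tert-butyldimethylsilyl)oxy]germacra-1(10),4,7(11)-trien-12,6-olide | CC(=O)OCC1=C2[C@@H](O[Si](C)(C)C(C)(C)C)C/C(C)=C/CC/C(C)=C/[C@H]2OC1=O | intermediate
36 | (6R,8S)-13-acetoxy-8-hydroxygermacra-1(10),4,7(11)-trien-12,6-olide | CC(=O)OCC1=C2[C@@H](O)C/C(C)=C/CC/C(C)=C/[C@H]2OC1=O | intermediate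
37 | (R)-3-bromo-2-hydroxy-2-methylpropanoic acid | OC(=O)[C@@](C)(O)CBr | starting material
38 | sodium (S)-2-methyloxirane-2-carboxylate (not isolated) | [Na+].[O-]C(=O)[C@@]1(C)OC1 | intermediate
39 | (R)-3-chloro-2-hydroxy-2-methylpropanoic acid | OC(=O)[C@@](C)(O)CCl | intermediate
40 | trimethylsilyl (R)-3-chloro-2-methyl-2-[(trimethylsilyl)oxy]propanoate (not isolated) | C[Si](C)(C)OC(=O)[C@@](C)(O[Si](C)(C)C)CCl | intermediate
41 | (S)-3-chloro-2-methyl-2-[(trimethylsilyl)oxy]propanoyl chloride | ClC(=O)[C@@](C)(O[Si](C)(C)C)CCl | intermediate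
42 | (6R,8S)-13-acetoxy-8-[(2R)-3-chloro-2-methyl-2-(trimethylsilyloxy)propanoyloxy]germacra-1(10),4,7(11)-trien-12,6-olide (not isolated) | CC(=O)OCC1=C2[C@@H](OC(=O)[C@@](C)(O[Si](C)(C)C)CCl)C/C(C)=C/CC/C(C)=C/[C@H]2OC1=O | intermediate
43 | (6R,8S)-13-acetoxy-8-[(2R)-3-chloro-2-hydroxy-2-methylpropanoyloxy]germacra-1(10),4,7(11)-trien-12,6-olide | CC(=O)OCC1=C2[C@@H](OC(=O)[C@@](C)(O)CCl)C/C(C)=C/CC/C(C)=C/[C@H]2OC1=O | intermediate
44 | CNP0255009.1, (1R,4R,5R,6S,8S,10R)-13-acetoxy-8-[(2R)-3-chloro-2-hydroxy-2-methylpropanoyloxy]-1,10:4,5-diepoxygermacr-7(11)-en-12,6-olide | CC(=O)OCC1=C2[C@@H](OC(=O)[C@@](C)(O)CCl)C[C@@]3(C)O[C@@H]3CC[C@@]3(C)O[C@@H]3[C@H]2OC1=O | target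

## Step count and least certain steps

Total step count: 28. Longest linear sequence: 23 steps (1, 2, 5–9, 11–24, 27, 28 from compound 1; the same length from compound 5 through steps 3 and 4).

Step 17 (key step). The most likely failure is intermolecular alkylation outrunning the ten-membered closure, or attack through the γ-carbon of the anion or at C5 of the bromide, because the chain must fold two E-alkenes around C7 before the termini meet. Fallback, from 21 and back at 29: the same C2–C3 bond is made by reductive coupling of two allylic bromides on nickel. Selective removal of the primary silyl group of 21 (HF·pyridine) gives the bis-allylic diol F1; CBr4/PPh3 converts both hydroxyls into the bis-allylic dibromide F2; F2 is cyclised with Ni(CO)4 (or Ni(cod)2 as the zerovalent nickel source) in N-methylpyrrolidone at high dilution. This gives the sulfur-free ring directly, so step 18 is skipped. The price is that allylnickel intermediates can erode E geometry and couple head to tail.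

Step 11. The most likely failure is poor facial selectivity or low conversion, because the aldehyde is a fully substituted enal and the neighbouring C6 centre may oppose the catalyst. Fallback, from 15 and back at 20:
- Brown allylation with (−)-Ipc2B(allyl), made from (+)-α-pinene and delivering allyl to the Si face, gives the homoallylic alcohol F3.
- Silylation (TBSOTf, 2,6-lutidine) gives the bis-silyl ether F4.
- Wacker oxidation (PdCl2, CuCl, O2, DMF/H2O) of the only monosubstituted alkene gives the methyl ketone F5.
- Horner–Wadsworth–Emmons olefination with trimethyl phosphonoacetate gives 20 after separation of the Z isomer.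

Step 20. The most likely failure is capture of the benzylic cation by adventitious water, or hydride abstraction at the doubly allylic C6–H, because seven-membered capture is slower than the usual five- and six-membered cases. Fallback, from 30 and back at 35: deliberate PMB removal with DDQ in wet CH2Cl2 gives the triol F6. TEMPO/PhI(OAc)2 oxidation then follows, in which only the C12 aldehyde can be trapped as a lactol and carried on, and gives the hydroxymethyl butenolide F7 after separation from material oxidised at C13. Acetylation (Ac2O, pyridine) gives 35.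

Step 18. The most likely failure is loss of positional or geometric integrity of the C1=C10 alkene, because the allylpalladium intermediate can equilibrate and accept hydride at C10. Fallback, from 28 to 29 with no new compound (F0): electron-transfer desulfonylation with Na(Hg) and Na2HPO4 in MeOH at low temperature, which cleaves C–S through a radical anion and protonates the allyl anion at its less substituted end without a metal–allyl complex.

Step 28. The most likely failure is poor facial selectivity at C1=C10, which is controlled only by ring conformation, or transannular opening of the product by the acid by-product. Fallback, from 43 to 44 with no new compound (F0): reagent-controlled Shi epoxidation with the D-fructose-derived ketone (KHSO5, buffered near pH 8, MeCN/dimethoxymethane/H2O, 0 °C). This catalyst imposes the R,R sense on E-trisubstituted alkenes whatever the substrate conformation and generates no carboxylic acid.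

## Further compounds

F1 | step 17 | (2E,4R,6S,8E)-6-[(tert-butyldimethylsilyl)oxy]-5-(2,2-dimethyl-1,3-dioxan-5-ylidene)-4-[(4-methoxybenzyl)oxy]-2,8-dimethyldeca-2,8-diene-1,10-diol | OC/C=C(C)/C[C@H](O[Si](C)(C)C(C)(C)C)C(=C1COC(C)(C)OC1)[C@H](OCc1ccc(OC)cc1)/C=C(C)/CO
F2 | step 17 | tert-butyl{[(2E,5S,7R,8E)-1,10-dibromo-6-(2,2-dimethyl-1,3-dioxan-5-ylidene)-7-[(4-methoxybenzyl)oxy]-3,9-dimethyldeca-2,8-dien-5-yl]oxy}dimethylsilane | BrC/C=C(C)/C[C@H](O[Si](C)(C)C(C)(C)C)C(=C1COC(C)(C)OC1)[C@H](OCc1ccc(OC)cc1)/C=C(C)/CBr
F3 | step 11 | (4S,6R,7E)-9-[(tert-butyldimethylsilyl)oxy]-5-(2,2-dimethyl-1,3-dioxan-5-ylidene)-6-[(4-methoxybenzyl)oxy]-8-methylnona-1,7-dien-4-ol | C=CC[C@H](O)C(=C1COC(C)(C)OC1)[C@H](OCc1ccc(OC)cc1)/C=C(C)/CO[Si](C)(C)C(C)(C)C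
F4 | step 11 | tert-butyldimethylsilyl ether of F3 | C=CC[C@H](O[Si](C)(C)C(C)(C)C)C(=C1COC(C)(C)OC1)[C@H](OCc1ccc(OC)cc1)/C=C(C)/CO[Si](C)(C)C(C)(C)C
F5 | step 11 | (4S,6R,7E)-4,9-bis[(tert-butyldimethylsilyl)oxy]-5-(2,2-dimethyl-1,3-dioxan-5-ylidene)-6-[(4-methoxybenzyl)oxy]-8-methylnon-7-en-2-one | CC(=O)C[C@H](O[Si](C)(C)C(C)(C)C)C(=C1COC(C)(C)OC1)[C@H](OCc1ccc(OC)cc1)/C=C(C)/CO[Si](C)(C)C(C)(C)C
F0 | step 18 | none | none
F6 | step 20 | (1(10)E,4E,6R,8S)-8-[(tert-butyldimethylsilyl)oxy]germacra-1(10),4,7(11)-triene-6,12,13-triol | OCC(CO)=C1[C@@H](O[Si](C)(C)C(C)(C)C)C/C(C)=C/CC/C(C)=C/[C@H]1O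
F7 | step 20 | (6R,8S)-8-[(tert-butyldimethylsilyl)oxy]-13-hydroxygermacra-1(10),4,7(11)-trien-12,6-olide | OCC1=C2[C@@H](O[Si](C)(C)C(C)(C)C)C/C(C)=C/CC/C(C)=C/[C@H]2OC1=O
F0 | step 28 | none | none
A1 | alternative 1 | diepoxy butenolide with tert-butyldimethylsilyl ethers on O8 and O13 | CC(C)(C)[Si](C)(C)OCC1=C2[C@@H](O[Si](C)(C)C(C)(C)C)C[C@@]3(C)O[C@@H]3CC[C@@]3(C)O[C@@H]3[C@H]2OC1=O
A2 | alternative 1 | ten-membered C4 tertiary alcohol with cis-5,6-epoxide, 1,10-epoxide, C12 methyl ester cis to C6 and silyl ethers on O8 and O13 | COC(=O)/C(CO[Si](C)(C)C(C)(C)C)=C1/[C@@H](O[Si](C)(C)C(C)(C)C)C[C@@]2(C)O[C@@H]2CC[C@@](C)(O)[C@H]3O[C@H]31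
A3 | alternative 2 | open-chain trans-4,5-epoxide with C1/C10 alkene and C6 silyl ether | CC(C)(C)[Si](C)(C)OC/C(C)=C/CC[C@@]1(C)O[C@@H]1[C@@H](O[Si](C)(C)C(C)(C)C)C(COCc1ccc(OC)cc1)=C1COC(C)(C)OC1
A4 | alternative 2 | α-chloro methyl ketone (C4 ketone, C5 chloride, C6 silyl ether) | CC(=O)[C@@H](Cl)[C@@H](O[Si](C)(C)C(C)(C)C)C(COCc1ccc(OC)cc1)=C1COC(C)(C)OC1
A5 | alternative 2 | (E)-5-[(tert-butyldimethylsilyl)oxy]-4-methylpent-3-enylmagnesium bromide | CC(C)(C)[Si](C)(C)OC/C(C)=C/CC[Mg]Br
A6 | alternative 3 | ten-membered dienolide with free C8 hydroxyl (identical with 36) | CC(=O)OCC1=C2[C@@H](O)C/C(C)=C/CC/C(C)=C/[C@H]2OC1=O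
A7 | alternative 3 | β-iodobutenolide with (E,E)-dienyl chain ending in the C8 aldehyde | CC(=O)OCC1=C(I)[C@@H](/C=C(C)/CC/C=C(C)/CC=O)OC1=O
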